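Ring A (C7, C8, C15, C14, C13, C12; fawcettimine numbering) is disconnected at C7–C8 and C13–C14 into acetone and bicyclic aldehyde 19, which already holds cyclopentenone ring B and azonine ring C. The feature exploited is the quaternary carbon C12, common to all three rings: it places the C13 aldehyde 1,3 to C7, the ring β-carbon of the cross-conjugated C5 dienone. Acetone, a 1,3-bis-nucleophile, is joined by a D-proline aldol at C13 and a 6-exo Michael closure at C7, forming ring A, two C–C bonds and the C13 and C7 stereocentres in one operation. Axial methylation at C15 and acetylation finish the route.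

Key step: step 10

Remark on numbering: N–C1–C2–C3=C4 (ring C), C5 (ketone), C6, C7 (ring-fusion CH), C8, C15 (C(CH3)O, methyl = C16), C14, C13 (CH–O), C12 (quaternary), C11–C10–C9–N. Ring A is the cyclohexane, ring B the cyclopentanone, ring C the nine-membered azonine.

Assumption: the copper–carbene catalyst of step 2 is taken to deliver the alkyl group to the enone face that gives the 3S ketone with the ligand enantiomer shown; if the sense is opposite, the enantiomeric ligand is used.

Compounds 1, 2, 5, 6, 12 and 20 are catalogue chemicals.

Step 1
Reactants: 1 3-ethoxycyclopent-2-en-1-one; 2 tributyl[(benzyloxy)methyl]stannane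
Product: 4 3-[(benzyloxy)methyl]cyclopent-2-en-1-one, via tertiary carbinol 3 (not isolated)
Conditions: 2, n-BuLi, THF, −78 °C; then 1, −78 → 0 °C; then 1 M HCl, 0 °C
Reagents that add atoms: water, O
Why: Tin–lithium exchange gives (benzyloxymethyl)lithium, which adds 1,2 to the vinylogous ester, and acid then hydrolyses the enol ether and eliminates water to transpose the carbonyl (Stork–Danheiser sequence), with no stereocenter formed.

Step 2
Reactants: 4 3-[(benzyloxy)methyl]cyclopent-2-en-1-one; 5 (3-bromopropoxy)(tert-butyl)dimethylsilane; 6 allyl iodide
Product: 8 (3S)-2-allyl-3-[(benzyloxy)methyl]-3-[3-(tert-butyldimethylsilyloxy)propyl]cyclopentan-1-one (C2 epimers), via bromomagnesium enolate 7 (not isolated)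
Conditions: 5, Mg, Et2O (Grignard reagent); Cu(OTf)2 (3 mol %), 1-[(2S)-1-hydroxy-4-methylpentan-2-yl]-3-mesityl-4,5-dihydroimidazolium hexafluorophosphate (4 mol %), 4, Et2O, −30 °C; then 6, DMPU, −30 °C → rt
Reagents that add atoms: none
Why: Copper–carbene catalysed asymmetric conjugate addition of the Grignard reagent to the β-substituted enone creates the quaternary stereocenter C12 under catalyst control of the enone face, and the regiodefined magnesium enolate 7 is C-allylated at C4 (tandem conjugate addition–enolate alkylation), whose configuration is irrelevant because C4 becomes sp2 in step 9.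

Step 3
Reactants: 8 (3S)-2-allyl-3-[(benzyloxy)methyl]-3-[3-(tert-butyldimethylsilyloxy)propyl]cyclopentan-1-one
Product: 10 (3S)-3-[(benzyloxy)methyl]-3-[3-(tert-butyldimethylsilyloxy)propyl]-2-(3-hydroxypropyl)cyclopentan-1-one, via catechol boronate 9 (not isolated)
Conditions: catecholborane, RhCl(PPh3)3 (2 mol %), THF, rt; then H2O2, NaOH, H2O, 0 °C
Reagents that add atoms: catecholborane, B1Oc2ccccc2O1 (boron is lost again on oxidation); hydrogen peroxide, OO
Why: Rhodium-catalysed hydroboration with catecholborane is anti-Markovnikov and far faster than the uncatalysed reduction of the ketone, so only the terminal alkene reacts and oxidation of the boronate 9 gives the primary alcohol.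

Step 4
Reactants: 10 (3S)-3-[(benzyloxy)methyl]-3-[3-(tert-butyldimethylsilyloxy)propyl]-2-(3-hydroxypropyl)cyclopentan-1-one
Product: 11 (3R)-3-[(benzyloxy)methyl]-2,3-bis(3-bromopropyl)cyclopentan-1-one
Conditions: Ph3PBr2 (2.5 equiv), CH2Cl2, 0 °C → rt
Reagents that add atoms: triphenylphosphine dibromide, BrP(Br)(c1ccccc1)(c1ccccc1)c1ccccc1
Why: Ph3PBr2 converts the primary alcohol and, under the same neutral conditions, the primary silyl ether into bromides through alkoxyphosphonium intermediates (Appel-type substitution), which spares a separate desilylation.

Step 5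
Reactants: 11 (3R)-3-[(benzyloxy)methyl]-2,3-bis(3-bromopropyl)cyclopentan-1-one; 12 2-nitrobenzenesulfonamide
Product: 13 N-(2-nitrophenylsulfonyl) bicyclic ketone (12S): cyclopentanone ring B fused at C4–C12 to azonine ring C with C12 bearing CH2OBn
Conditions: Cs2CO3, Bu4NI (cat.), DMF (0.01 M), 60 °C, slow addition of 11
Reagents that add atoms: none
Why: Double N-alkylation of the acidic sulfonamide (Fukuyama-type alkylation) at high dilution closes the nine-membered ring C between chains held on adjacent ring carbons, the carbonate base being too weak to enolise the ketone, and either C4 epimer can cyclise.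

Step 6
Reactants: 13 N-(2-nitrophenylsulfonyl) bicyclic ketone
Product: 14 bicyclic amino ketone (12S) with free ring-C NH
Conditions: PhSH, K2CO3, MeCN, rt
Reagents that add atoms: none
Why: Thiolate attacks the nitroarene at the sulfonyl-bearing carbon and the sulfonamide collapses with loss of SO2 (Fukuyama denosylation), which is safe here because no Michael acceptor is present yet.

Step 7
Reactants: 14 bicyclic amino ketone
Product: 15 N-formyl bicyclic ketone benzyl ether (12S)
Conditions: HCO2Et (neat), 60 °C
Reagents that add atoms: ethyl formate, CCOC=O
Why: Aminolysis of ethyl formate N-formylates the secondary amine, any transannular hemiaminal with the C5 ketone being in equilibrium with the free amine.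

Step 8
Reactants: 15 N-formyl bicyclic ketone benzyl ether
Product: 16 N-formyl bicyclic keto alcohol (12S) with C13 as CH2OH
Conditions: H2 (1 atm), Pd(OH)2/C, EtOH, rt
Reagents that add atoms: none
Why: Hydrogenolysis cleaves the benzyl ether cleanly because the molecule holds no alkene at this stage.

Step 9
Reactants: 16 N-formyl bicyclic keto alcohol
Product: 19 (12S)-dienone aldehyde with C13 formyl on C12 plus C6=C7 and (E)-C3=C4 flanking the C5 ketone, via keto aldehyde 17 (not isolated), via enone aldehyde 18 (not isolated)
Conditions: 2-iodoxybenzoic acid (IBX, 3.5 equiv), DMSO, rt → 75 °C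
Reagents that add atoms: none
Why: IBX first oxidises the primary alcohol to the non-enolisable aldehyde 17 and on heating dehydrogenates the ketone through its enols on both sides (IBX dehydrogenation of ketones), giving C6=C7 and the exocyclic C3=C4 alkene, for which the nine-membered ring should favour the E-enone in which C2 is cis to C12.

Step 10
Reactants: 19 (12S)-dienone aldehyde; 20 acetone
Product: 22 tricyclic ketol (7S,12S,13S) with ring A closed carrying C13–OH and the C15 ketone, via aldol adduct 21 (not isolated)
Conditions: D-proline (30 mol %), acetone–DMSO (1:4), rt; then DBU (0.5 equiv), 0 °C → rt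
Reagents that add atoms: none
Why: The D-proline enamine of acetone adds to the non-enolisable C13 aldehyde through the hydrogen-bonded chair transition state of the proline aldol reaction, and the methyl ketone 21 so formed closes ring A by conjugate addition of its terminal enolate carbon C8 to C7, the ring β-carbon of the cross-conjugated dienone, once DBU is added. The closest known reactions are the proline-catalysed acetone aldol with α-branched aldehydes and the base-mediated intramolecular Michael addition of a ketone to a cyclopentenone, together a formal [3+3] aldol–Michael annulation. Ring A closes in a 6-(enolendo)-exo-trig mode. C13 is set by the catalyst, D-proline being expected to give the 13S carbinol just as L-proline gives the R carbinol from pivalaldehyde, whereas C7 is set by the substrate, because the three-atom tether hangs from C12 and reaches C7 only on the face syn to C13, which enforces the cis ring fusion. The step needs chemoselectivity for the aldehyde over the enones in the aldol and site selectivity for C7 over C3 in the Michael addition: the first rests on the low reactivity of acetone enamines towards enones, the second on ring size (six- against seven-membered closure) and on the higher electrophilicity of the endocyclic β-carbon. Enolisation towards C14 is unproductive (four-membered ring), so only the C8 enolate cyclises and the exocyclic C3=C4 enone of the target survives.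

Step 11
Reactants: 22 tricyclic ketol
Product: 23 tricyclic diol (7S,12S,13S,15S) with cis C13–OH and tertiary C15(CH3)–OH
Conditions: AlMe3 (5 equiv), toluene, −40 → 0 °C
Reagents that add atoms: trimethylaluminium, C[Al](C)C
Why: Excess AlMe3 in a hydrocarbon solvent adds to cyclohexanones from the axial direction (1,2-addition through a two-aluminium transition state), which on the chair with equatorial C13–O places the methyl group axial and the new hydroxyl equatorial and cis to the C13 hydroxyl, while the saturated C15 ketone should react ahead of the hindered conjugated C5 ketone and the formamide.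

Step 12
Reactants: 23 tricyclic diol
Product: 24 CNP0137427.1 (target diacetate)
Conditions: Ac2O, Sc(OTf)3 (5 mol %), MeCN, −20 → 0 °C
Reagents that add atoms: acetic anhydride, CC(=O)OC(C)=O
Why: Sc(OTf)3-catalysed acylation with acetic anhydride esterifies both the hindered secondary and the tertiary hydroxyl at low temperature without elimination.

Compound list
1 | 3-ethoxycyclopent-2-en-1-one | CCOC1=CC(=O)CC1 | starting material
2 | tributyl[(benzyloxy)methyl]stannane | CCCC[Sn](CCCC)(CCCC)COCc1ccccc1 | starting material
3 | 1-[(benzyloxy)methyl]-3-ethoxycyclopent-2-en-1-ol (racemic, not isolated) | CCOC1=CC(O)(COCc2ccccc2)CC1 | intermediate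
4 | 3-[(benzyloxy)methyl]cyclopent-2-en-1-one | O=C1C=C(COCc2ccccc2)CC1 | intermediate
5 | (3-bromopropoxy)(tert-butyl)dimethylsilane | BrCCCO[Si](C)(C)C(C)(C)C | starting material
6 | allyl iodide | C=CCI | starting material
7 | bromomagnesium enolate of the conjugate adduct (3S, not isolated) | Br[Mg]OC1=C[C@](COCc2ccccc2)(CCCO[Si](C)(C)C(C)(C)C)CC1 | intermediate
8 | (3S)-2-allyl-3-[(benzyloxy)methyl]-3-[3-(tert-butyldimethylsilyloxy)propyl]cyclopentan-1-one (C2 epimers) | O=C1CC[C@@](COCc2ccccc2)(CCCO[Si](C)(C)C(C)(C)C)C1CC=C | intermediate
9 | catechol boronate of 8 at the terminal carbon of the former allyl group (not isolated) | O=C1CC[C@@](COCc2ccccc2)(CCCO[Si](C)(C)C(C)(C)C)C1CCCB3Oc4ccccc4O3 | intermediate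
10 | (3S)-3-[(benzyloxy)methyl]-3-[3-(tert-butyldimethylsilyloxy)propyl]-2-(3-hydroxypropyl)cyclopentan-1-one | O=C1CC[C@@](COCc2ccccc2)(CCCO[Si](C)(C)C(C)(C)C)C1CCCO | intermediate
11 | (3R)-3-[(benzyloxy)methyl]-2,3-bis(3-bromopropyl)cyclopentan-1-one | O=C1CC[C@@](COCc2ccccc2)(CCCBr)C1CCCBr | intermediate
12 | 2-nitrobenzenesulfonamide | NS(=O)(=O)c1ccccc1[N+](=O)[O-] | starting material
13 | N-(2-nitrophenylsulfonyl) bicyclic ketone (12S; rings B and C, C12–CH2OBn) | O=C1CC[C@@]2(COCc3ccccc3)CCCN(S(=O)(=O)c3ccccc3[N+](=O)[O-])CCCC12 | intermediate
14 | bicyclic amino ketone (12S) | O=C1CC[C@@]2(COCc3ccccc3)CCCNCCCC12 | intermediate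
15 | N-formyl bicyclic ketone benzyl ether (12S) | O=C1CC[C@@]2(COCc3ccccc3)CCCN(C=O)CCCC12 | intermediate
16 | N-formyl bicyclic keto alcohol (12S) | OC[C@@]12CCC(=O)C1CCCN(C=O)CCC2 | intermediate
17 | N-formyl bicyclic keto aldehyde (12S, not isolated) | O=C[C@@]12CCC(=O)C1CCCN(C=O)CCC2 | intermediate
18 | N-formyl bicyclic enone aldehyde with C6=C7 (12S, not isolated) | O=C[C@@]12C=CC(=O)C1CCCN(C=O)CCC2 | intermediate
19 | N-formyl bicyclic dienone aldehyde (12S; C6=C7 and E-C3=C4) | O=C[C@@]12C=CC(=O)/C1=C/CCN(C=O)CCC2 | intermediate
20 | acetone | CC(C)=O | starting material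
21 | aldol adduct (12S,13S; C13 carbinol carrying the 2-oxopropyl chain, not isolated) | CC(=O)C[C@H](O)[C@@]12C=CC(=O)/C1=C/CCN(C=O)CCC2 | intermediate
22 | tricyclic ketol (7S,12S,13S) | O[C@H]1CC(=O)C[C@H]2CC(=O)/C3=C/CCN(C=O)CCC[C@@]321 | intermediate
23 | tricyclic diol (7S,12S,13S,15S) | O[C@H]1C[C@@](C)(O)C[C@H]2CC(=O)/C3=C/CCN(C=O)CCC[C@@]321 | intermediate
24 | CNP0137427.1 | CC(=O)O[C@H]1C[C@@](C)(OC(C)=O)C[C@H]2CC(=O)/C3=C/CCN(C=O)CCC[C@@]321 | target

Total step count: 12. Longest linear sequence: 12 steps (fully linear from 1).

Steps most likely to fail

Step 10. The amine catalyst and the acetone enamine may add reversibly to the cross-conjugated dienone faster than the enamine adds to the hindered neopentyl aldehyde, so that C13 forms with poor facial control; retro-aldol equilibration under DBU may erode C13 further. The fallback sets out from 19 and returns at 22. The aldol is run under reagent control with the diisopinocampheylboron enolate of acetone (acetone, B-chlorodiisopinocampheylborane of the antipode matched to the 13S carbinol, Et3N, Et2O, −78 °C, non-oxidative work-up with diethanolamine). The aldol adduct 21 is isolated, and ring A is then closed in a separate step with catalytic DBU in CH2Cl2 at 0 °C. No compound outside the list arises (entry F0).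

Step 9. Dehydrogenation may run on along ring C towards C2–C1 or stop after the first alkene, and the neopentyl aldehyde may degrade during prolonged heating with the oxidant. The fallback sets out from 15 and returns at 19. The unsaturation is installed before the alcohol is freed, by two enolate-based dehydrogenations with N-tert-butylbenzenesulfinimidoyl chloride. LiN(i-Pr)2 (THF, −78 °C) deprotonates 15 at the less hindered C6 and gives the enone benzyl ether F1. A second cycle, in which only C4 can still be deprotonated, gives the dienone benzyl ether F2. BCl3 (CH2Cl2, −78 °C) cleaves the benzyl ether to the dienone alcohol F3, and Dess–Martin periodinane oxidises it to 19.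

Step 11. Facial selectivity may be poor (equatorial delivery of methyl, possibly from aluminium bound to the C13 alkoxide, would give the C15 epimer), and addition to the C5 enone may compete. The fallback sets out from 22 and returns at 23. The carbon is delivered as methylene by dimethylsulfonium methylide (Me3S+ I−, KN(SiMe3)2, THF, −10 °C), which adds irreversibly from the axial direction and should give the spiro-epoxide F4 with equatorial oxygen (Corey–Chaykovsky reaction). MgI2 (Et2O) opens the epoxide at its primary carbon to the iodohydrin F5, and Bu3SnH/AIBN (benzene, 80 °C) removes the iodine to give 23.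

Further compounds
F0 | step 10 | none | none
F1 | step 9 | N-formyl bicyclic enone benzyl ether with C6=C7 (12S) | O=C1C=C[C@@]2(COCc3ccccc3)CCCN(C=O)CCCC12
F2 | step 9 | N-formyl bicyclic dienone benzyl ether (12S; C6=C7 and E-C3=C4) | c3ccccc3COC[C@@]12C=CC(=O)/C1=C/CCN(C=O)CCC2
F3 | step 9 | N-formyl bicyclic dienone alcohol (12S) | OC[C@@]12C=CC(=O)/C1=C/CCN(C=O)CCC2
F4 | step 11 | spiro-epoxide at C15 (oxygen equatorial, 7S,12S,13S,15S) | O[C@H]1C[C@]2(CO2)C[C@H]3CC(=O)/C4=C/CCN(C=O)CCC[C@@]431
F5 | step 11 | iodohydrin with C16 as CH2I and tertiary C15–OH | O[C@H]1C[C@@](CI)(O)C[C@H]2CC(=O)/C3=C/CCN(C=O)CCC[C@@]321
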